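At 30.0 min the cedar flask has a leftover: target 64.4% and free starting material (the limiting reagent) 0.9% leave 34.7% of the charge in neither form. Cedar is the flask we are asked about, so "now" is that target reading, within its scatter.

all flasks: starting material 0.038 M; free enzyme 0.01 mol%; temperature 37 °C
- cedar: second substrate 2.5 equiv; the very flask that is asked about, followed so far
- flask: second substrate 2.50 equiv; time 30 min

- cedar (time / min: target / %, starting material / %): 4.00: 25.8, 49.5; 8.00: 44.0, 14.6; 12.0: 53.2, 4.4; 15.0: 56.3, 2.9; 20.0: 60.4, 1.9; 25.0: 62.8, 1.4; 30.0: 64.4, 0.9

(scatter of a reading: 0.3 percentage points)

- target taken out counts as made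
- additions bring no volume worth counting
- a reading of starting material is of its free form alone

- alpha: change nothing and wait 30 min more
- gamma: at 30 min add free enzyme, 100% of the amount charged, then wait 30 min
- zeta: at 30 min take out 90% of the target then present, then wait 30 min
- epsilon: at 30 min add second substrate, 50.0% of the amount charged, then wait 30 min

1. target, in percent of the starting material first charged, at 30 min
2. what to do for the largest gain in target; "none" if nothing gains more than 2 percentage points (alpha / gamma / zeta / epsilon / none)
3. target present, with what was taken out counted in, in percent of the starting material first charged, after alpha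
4. target present, with what was taken out counted in, in percent of the starting material first charged, after gamma

1. At 8.00 min the missing part reads 41.4% against target 44.0%. So we take starting material as held one-for-one by a partner made with the target, either the target itself or a coproduct.

2. Late on, the unreacted starting material, free or held, is the charge minus target, and the free partner is target minus that. We call the first over the second the ratio, and take [starting material] to follow it.

3. From 20.0 min to 30.0 min the mean rate is 0.00400 /min of the charge. The ratio at the middle reading is 1.45. Rate over ratio is the drain constant 0.00275 /min, a reading that carries the scatter.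

4. Alpha from above: hold the ratio at today's 1.24, which gives 74.6%. From below: hold it at its value at that ceiling, 0.516, which gives 68.7%.

5. Tightened: take the ratio midway through the mean of those two gains, 68.0% of target. The gain is 7.3 percentage points, so alpha ends near 71.7%.

6. Gamma makes the constant twice as large if the enzyme lasts, so its gain lies between 7.3 points and 15 points. The same midway step gives 69.9% of target, a gain of 12 points and an end near 76.9%.

7. Zeta gains 7.3 points if the partner is a coproduct and more if it is the target. The readings cannot tell these apart, so we commit to gamma, whose gain stands on either view.

The forecast gives 64.4%, zeta, 72% inside our alpha bracket, and 76.8%. It argues: “Removing target frees the bound material, gaining roughly 25–30, so zeta is best.”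

The flask gives 64.7%, 72.1% and 77.4%, and the best move is gamma.

    starting material + first product ⇌ idle adduct, settled at all times (K = 2700 /M, ΔH = −25.0 kJ/mol)
    free enzyme → unfolded enzyme (k = 1.20 × 10⁻⁴ /s, Ea = 212 kJ/mol)
    starting material + free enzyme ⇌ first complex (K = 130 /M, k = 36000 /M/s, Ea = 14.0 kJ/mol, ΔH = −77.0 kJ/mol)
    second complex → free enzyme + target (k = 180 /s, Ea = 54.0 kJ/mol)
    second substrate + loaded enzyme ⇌ second complex (K = 140 /M, k = 6300 /M/s, Ea = 17.0 kJ/mol, ΔH = −37.0 kJ/mol)
    first complex ⇌ loaded enzyme + first product (K = 0.0880 M, k = 15.0 /s, Ea = 58.0 kJ/mol, ΔH = −16.0 kJ/mol)
    (constants at 37 °C)

Gamma gains 13 points; alpha, zeta and epsilon each gain 7.4 points. The partner is first product, and idle adduct holds 34.2% at 30.0 min. The neighbour flask, with other charges as in cedar, runs at 0.04 mol% of free enzyme for 30 min, worth 90.0 min beyond cedar's reading at cedar's constant 0.00275 /min. Taking the ratio midway through a guessed gain of 16 points gives 72.2% of target, a gain of 16 points, and an end near 79.9%. The neighbour flask gives 81.6%, with unfolded enzyme at 17.9% of the catalyst charged.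

(The readings are calculated from invented constants; noise was put on by code.)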